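- Wednesday's run is my yardstick: epsilon repeats it, so the readings below can be taken as one curve of target against time.

| flask | starting material | coupling partner | protic impurity | remark | time |
|---|---|---|---|---|---|
| Wednesday's | 0.10 M | 0.25 M | 0.010 M | run made earlier |  |
| Monday's | 0.050 M | 0.25 M | 0.010 M | run made earlier |  |
| Tuesday's | 0.075 M | 0.25 M | 0.010 M | run made earlier |  |
| Saturday's | 0.10 M | 0.25 M | 0.015 M | run made earlier |  |
| delta | 0.10 M (fed, over 32.0 h) | 0.250 M | 0.0100 M | all but starting material at the start; starting material goes in evenly over 32.0 h, the run ends at 40 h | 40 h |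
| alpha | 0.10 M | 0.250 M | 0.0100 M | a single well-mixed tank run continuously and read at steady state, 40 h in it on average |  |
| epsilon | 0.10 M | 0.250 M | 0.0100 M | everything together in a closed stirred flask, run for 40 h | 40 h |
| eta | 0.10 M | 0.250 M | 0.0100 M | a single well-mixed tank run continuously and read at steady state, 120 h in it on average |  |

| run | time / h | target / % |
|---|---|---|
| Wednesday's | 2.50 | 0.7 |
| Wednesday's | 8.00 | 4.9 |
| Wednesday's | 15.0 | 12.0 |
| Wednesday's | 20.0 | 15.5 |
| Wednesday's | 30.0 | 20.5 |
| Wednesday's | 40.0 | 22.6 |
| Monday's | 3.00 | 0.8 |
| Monday's | 5.00 | 3.0 |
| Monday's | 8.00 | 4.4 |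
| Monday's | 15.0 | 11.5 |
| Monday's | 25.0 | 18.8 |
| Monday's | 40.0 | 21.7 |
| Tuesday's | 6.00 | 3.8 |
| Tuesday's | 12.0 | 9.3 |
| Tuesday's | 20.0 | 16.0 |
| Tuesday's | 25.0 | 19.2 |
| Tuesday's | 30.0 | 20.7 |
| Tuesday's | 40.0 | 20.7 |
| Saturday's | 3.00 | 0.7 |
| Saturday's | 6.00 | 2.8 |
| Saturday's | 12.0 | 8.0 |
| Saturday's | 20.0 | 15.8 |
| Saturday's | 40.0 | 22.0 |

(scatter of a reading: 0.5 percentage points)

- the stated concentrations are those of everything mixed, before any reaction; amounts are the same in each set-up
- the numbers in the tables scatter with a standard deviation of 0.5 percentage points
- the feed brings no volume worth counting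
- the earlier runs were made in a closed, stirred flask

1. the set-up with the highest amount of target at the outlet or at the end, in percent of the starting material put in ("none" if the first two lie within 2 percentage points) (delta / alpha / epsilon / eta / none)
2. amount of target at the outlet or at the end, in percent of the starting material put in, delta
3. amount of target at the outlet or at the end, in percent of the starting material put in, alpha
4. amount of target at the outlet or at the end, in percent of the starting material put in, epsilon
5. amount of target at the outlet or at the end, in percent of the starting material put in, eta

- First instants: Wednesday's run shows 0.7 % of target at 2.50 h, so there is a lag to watch. At 6.00 h, Saturday's run, with 0.015 M of protic impurity, shows 2.8 %, less than Tuesday's 3.8 % with 0.010 M. That is a hint, since the two also differ in starting material.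
- Middle: Wednesday's run climbs from 12.0 % at 15.0 h to 15.5 % at 20.0 h.
- End: Wednesday's run gains 2.1 percentage points over its last 10.0 h, and Tuesday's reads 20.7 % at 30.0 h and 20.7 % at 40.0 h, so within their scatter the readings are flattening.
- Monday's run, with half the starting material, ends at 21.7 % against 22.6 %. I read this as pseudo-first-order behaviour in starting material, and so I assume each portion follows the curve by its own age.
- The mean age is the average time a portion of starting material has spent in the flask when it is read. In delta, portions are 8.00 h to 40 h old, so the mean age is 24.0 h.
- My own reckoning: between the readings at 20.0 h and 30.0 h, the curve at that age gives 17.5 % for delta, and epsilon should repeat 22.6 %. A tank mixes fresh and old portions, and eta's 120 h lies past the last reading, so I give no tank figures.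
- The forecast says 16.7 % for delta, 15.5 % for alpha, 22.4 % for epsilon and 13 % for eta, with epsilon ahead. It differs from my delta figure, and it holds that target “is probably consumed in series”.
- The flasks give 16.5 % for delta, 12.1 % for alpha, 22.3 % for epsilon and 8.54 % for eta, so epsilon holds the most target.

    starting material + coupling partner → intermediate + by-product (k = 0.240 M⁻¹ h⁻¹)
    intermediate → target (k = 0.0480 h⁻¹)
    starting material + protic impurity → quenched substrate (k = 110 M⁻¹ h⁻¹)
    target → over-reaction product A (k = 1.20 × 10⁻⁴ h⁻¹)
    target → over-reaction product B (k = 0.0540 h⁻¹)

- Target's half-life by its passing into over-reaction product B alone is 13 h, close to the 12 h half-life of starting material by coupling alone in epsilon, the other concentrations as charged. Delta's mean age of 24.0 h is twice that target half-life, and delta's 16.5 % lies 1 point under my mark. Read at 3.0 d, the same delta flask has a mean age of 56.0 h, older than epsilon's 40 h, yet it holds less target than epsilon, 19.1 %, with over-reaction product B at 46.4 %.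

The numbers in the tables stem from a simulated flask for substances that don't exist, noise included.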